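**Retrosynthetic overview**

- The two ring B side chains go on last. The 3'-bromo-5'-iodoflavanone takes the alkynol by Sonogashira coupling at C3'–I and the prenyl group by Stille coupling at C5'–Br; cis-semihydrogenation and desilylation then give the target.
- Feature used: on ring A, C8a (bonded to O1) and C4a (bonded to the C4 carbonyl) are neighbouring carbons, and C5, the next carbon after C4a, carries oxygen. This contiguous O1–C8a / C4a–C4 / C5–O array is what a 3-alkoxybenzyne gives when an O-nucleophile adds at the distal aryne carbon and the ortho carbanion is acylated.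
- Key disconnection: O1–C8a and C4–C4a are cut together, giving 3,5-bis(methoxymethoxy)benzyne (stored as its 2-silylaryl triflate) and an (S)-3-aryl-3-hydroxypropanoate. Ring C is the only ring made; rings A and B are bought.
- The aryne precursor comes from phloroglucinol (bis-MOM ether, carbamate-directed ortho-silylation, carbamate to triflate). The hydroxy ester comes from methyl 3-bromo-4-hydroxybenzoate (iodination, O-methylation, Claisen condensation, asymmetric transfer hydrogenation, which sets C2).

Key step: step 9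

Remark: the ruthenium catalyst with (S,S)-TsDPEN is assumed to reduce the aryl keto ester with the same facial sense as acetophenone, giving the (S)-carbinol (the (R,R)-catalyst is used if the opposite sense is found); the chelated 5-hydroxyl is left free after step 10 and only the 7-hydroxyl is silylated.

**Route**

Step 1
Reactants: 1 phloroglucinol
Product: 2 3,5-bis(methoxymethoxy)phenol
Conditions: MOMCl (2.1 equiv), iPr2NEt (2.5 equiv), CH2Cl2/DMF, 0 °C to rt; chromatographic separation from the mono- and tris-ethers
Reagents that add atoms: chloromethyl methyl ether, COCCl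
Why: Williamson-type O-alkylation of the phenoxide with the α-chloro ether; the three hydroxyls are equivalent, so the bis-ether should be the main component of a statistical mixture at this stoichiometry and is separable by polarity.

Step 2
Reactants: 2 3,5-bis(methoxymethoxy)phenol
Product: 3 3,5-bis(methoxymethoxy)phenyl N-isopropylcarbamate
Conditions: iPrNCO (1.3 equiv), Et3N (0.2 equiv), CH2Cl2, rt
Reagents that add atoms: isopropyl isocyanate, CC(C)N=C=O
Why: Base-catalysed addition of a phenol to an isocyanate (carbamoylation) should install the directing group cleanly, with no by-product.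

Step 3
Reactants: 3 3,5-bis(methoxymethoxy)phenyl N-isopropylcarbamate
Product: 7 3,5-bis(methoxymethoxy)-2-(trimethylsilyl)phenyl N-isopropylcarbamate, via N-silyl carbamate 4 (not isolated), via ortho-lithio carbamate 5 (not isolated), via N-silyl C-silyl carbamate 6 (not isolated)
Conditions: TBSOTf (1.1 equiv), TMEDA (1.1 equiv), Et2O, 0 °C to rt; then TMEDA (2 equiv), n-BuLi (2 equiv), −78 °C; TMSCl, −78 °C to rt; aq NaHSO4 work-up
Reagents that add atoms: chlorotrimethylsilane, C[Si](C)(C)Cl
Why: Directed ortho-metalation, in which the in situ N-silylated carbamate is the strongest director on the ring and each of its two equivalent ortho positions is also flanked by a methoxymethoxy group, so lithiation and silyl quench should occur at C2 and not between the two acetal ethers, and the N-silyl group is lost on the mildly acidic work-up.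

Step 4
Reactants: 7 3,5-bis(methoxymethoxy)-2-(trimethylsilyl)phenyl N-isopropylcarbamate
Product: 9 3,5-bis(methoxymethoxy)-2-(trimethylsilyl)phenyl trifluoromethanesulfonate, via 3,5-bis(methoxymethoxy)-2-(trimethylsilyl)phenol 8 (not isolated)
Conditions: DBU (1.5 equiv), Et2NH (1.2 equiv), MeCN, 40 °C; then PhNTf2 (1.5 equiv), rt
Reagents that add atoms: N-phenylbis(trifluoromethanesulfonimide), O=S(=O)(N(c1ccccc1)S(=O)(=O)C(F)(F)F)C(F)(F)F
Why: E1cB cleavage of the N-monoalkyl carbamate (isocyanate expelled and trapped by diethylamine) frees the phenoxide, which is sulfonylated in the same pot under conditions that leave the acetal ethers and the aryl–silicon bond untouched.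

Step 5
Reactants: 10 methyl 3-bromo-4-hydroxybenzoate
Product: 11 methyl 3-bromo-4-hydroxy-5-iodobenzoate
Conditions: NIS (1.05 equiv), TsOH·H2O (cat.), MeCN, rt
Reagents that add atoms: N-iodosuccinimide, O=C1CCC(=O)N1I
Why: Electrophilic aromatic iodination of a phenol, for which the only free activated position is the second ortho carbon (para is blocked by the ester).

Step 6
Reactants: 11 methyl 3-bromo-4-hydroxy-5-iodobenzoate
Product: 12 methyl 3-bromo-5-iodo-4-methoxybenzoate
Conditions: MeI (1.5 equiv), K2CO3 (2 equiv), DMF, rt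
Reagents that add atoms: iodomethane, CI
Why: Williamson etherification of an acidic 2,6-dihalophenol should proceed readily despite the flanking halogens.

Step 7
Reactants: 12 methyl 3-bromo-5-iodo-4-methoxybenzoate; 13 methyl acetate
Product: 15 methyl 3-(3-bromo-5-iodo-4-methoxyphenyl)-3-oxopropanoate, via lithium enolate of methyl acetate 14 (not isolated)
Conditions: LiN(SiMe3)2 (3 equiv), methyl acetate (3 equiv), THF, −78 °C; then 12, −78 to 0 °C; aq NH4Cl
Reagents that add atoms: none
Why: Crossed Claisen condensation in which the non-enolisable benzoate can only be the acceptor and deprotonation of the β-keto ester drives the equilibrium; the silylamide base is too weak to metalate the halogenated ring.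

Step 8
Reactants: 15 methyl 3-(3-bromo-5-iodo-4-methoxyphenyl)-3-oxopropanoate
Product: 16 methyl (S)-3-(3-bromo-5-iodo-4-methoxyphenyl)-3-hydroxypropanoate
Conditions: RuCl[(S,S)-TsDPEN](p-cymene) (1 mol%), HCO2H/Et3N (5:2), EtOAc, rt
Reagents that add atoms: none
Why: Noyori asymmetric transfer hydrogenation, in which the aryl group of the ketone aligns with the η6-arene of the catalyst so that hydride is delivered to one face and the (S)-carbinol (the future C2) should form, with the aryl halides untouched because no low-valent metal capable of oxidative addition is present.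

Step 9
Reactants: 16 methyl (S)-3-(3-bromo-5-iodo-4-methoxyphenyl)-3-hydroxypropanoate; 9 3,5-bis(methoxymethoxy)-2-(trimethylsilyl)phenyl trifluoromethanesulfonate
Product: 20 (S)-2-(3-bromo-5-iodo-4-methoxyphenyl)-5,7-bis(methoxymethoxy)chroman-4-one, via sodium alkoxide of the hydroxy ester 17 (not isolated), via 3,5-bis(methoxymethoxy)benzyne 18 (not isolated), via O-arylated aryl anion 19 (not isolated)
Conditions: NaH (1.05 equiv), THF, 0 °C; then 9 (1.6 equiv), CsF (4 equiv), 18-crown-6 (4 equiv), THF, 0 °C to rt; aq NH4Cl at 0 °C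
Reagents that add atoms: none
Why: Proposed new method: fluoride removes the trimethylsilyl group of 9 and triflate departs to give aryne 18; alkoxide 17 adds at the aryne carbon distal to the flanking methoxymethoxy group (bond O1–C8a), because the distorted aryne is more electrophilic there and carbanion 19 then sits ortho to oxygen, where it is inductively stabilised; 19 attacks the ester carbonyl five atoms away and methoxide is expelled (bond C4–C4a). The closest known reaction type is the fluoride-triggered annulation of arynes with salicylate esters to xanthones (O-arylation, then intramolecular acylation of the aryl anion), extended here from a phenoxide to an aliphatic β-alkoxide, and the ring-closing half resembles a Parham acylation. Ring C closes by 6-exo-trig acyl substitution. No stereocentre is created: neither the C2–O nor the C2–H bond is touched, so C2 keeps the (S) configuration set in step 8. The step needs regioselective attack on the unsymmetrical aryne, secured by the alkoxy group next to the triple bond, and acylation faster than proton capture, retro-aldol cleavage or β-elimination, secured by an aprotic medium, a fully preformed alkoxide (no free hydroxyl as proton source), low temperature and surplus aryne that consumes the released methoxide before it can open ring C.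

Step 10
Reactants: 20 (S)-2-(3-bromo-5-iodo-4-methoxyphenyl)-5,7-bis(methoxymethoxy)chroman-4-one
Product: 21 (S)-2-(3-bromo-5-iodo-4-methoxyphenyl)-5,7-dihydroxychroman-4-one
Conditions: HCl (3 M) in MeOH/THF, 45 °C
Reagents that add atoms: none
Why: Acid-catalysed acetal methanolysis removes both methoxymethyl ethers while the molecule still has no acid-sensitive allylic alcohol, and the flavanone ring and C2 are stable to acid.

Step 11
Reactants: 21 (S)-2-(3-bromo-5-iodo-4-methoxyphenyl)-5,7-dihydroxychroman-4-one
Product: 22 (S)-2-(3-bromo-5-iodo-4-methoxyphenyl)-5-hydroxy-7-(triisopropylsilyloxy)chroman-4-one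
Conditions: TIPSCl (1.1 equiv), imidazole (2.2 equiv), DMF, 0 °C
Reagents that add atoms: triisopropylsilyl chloride, CC(C)[Si](Cl)(C(C)C)C(C)C
Why: Chemoselective silylation of the acidic, unhindered 7-hydroxyl, since the 5-hydroxyl is locked in a hydrogen bond to the C4 carbonyl and is inert to a silyl chloride with imidazole.

Step 12
Reactants: 22 (S)-2-(3-bromo-5-iodo-4-methoxyphenyl)-5-hydroxy-7-(triisopropylsilyloxy)chroman-4-one; 23 2-methyl-3-butyn-2-ol
Product: 24 (S)-2-[3-bromo-5-(3-hydroxy-3-methylbut-1-yn-1-yl)-4-methoxyphenyl]-5-hydroxy-7-(triisopropylsilyloxy)chroman-4-one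
Conditions: PdCl2(PPh3)2 (3 mol%), CuI (5 mol%), Et3N, THF, rt
Reagents that add atoms: none
Why: Sonogashira coupling at room temperature, where zerovalent palladium inserts into the C–I bond far faster than into the C–Br bond, so only the iodide should be alkynylated, and the mild amine at room temperature should not open ring C.

Step 13
Reactants: 24 (S)-2-[3-bromo-5-(3-hydroxy-3-methylbut-1-yn-1-yl)-4-methoxyphenyl]-5-hydroxy-7-(triisopropylsilyloxy)chroman-4-one; 25 tributyl(3-methylbut-2-en-1-yl)stannane
Product: 26 (S)-5-hydroxy-2-[3-(3-hydroxy-3-methylbut-1-yn-1-yl)-4-methoxy-5-(3-methylbut-2-en-1-yl)phenyl]-7-(triisopropylsilyloxy)chroman-4-one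
Conditions: Pd(PPh3)4 (10 mol%), DMF, 90 °C, degassed
Reagents that add atoms: none
Why: Migita–Kosugi–Stille coupling, in which oxidative addition of zerovalent palladium to the aryl bromide, allyl transfer from tin and reductive elimination at the less hindered primary allyl terminus should give the linear prenyl arene under neutral, fluoride-free conditions that spare the flavanone and the silyl ether.

Step 14
Reactants: 26 (S)-5-hydroxy-2-[3-(3-hydroxy-3-methylbut-1-yn-1-yl)-4-methoxy-5-(3-methylbut-2-en-1-yl)phenyl]-7-(triisopropylsilyloxy)chroman-4-one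
Product: 27 (S)-5-hydroxy-2-[3-((Z)-3-hydroxy-3-methylbut-1-en-1-yl)-4-methoxy-5-(3-methylbut-2-en-1-yl)phenyl]-7-(triisopropylsilyloxy)chroman-4-one
Conditions: H2 (1 atm), Pd/CaCO3 poisoned with Pb(OAc)2 (Lindlar catalyst), quinoline, EtOAc, rt, stopped after one equivalent of H2
Reagents that add atoms: none
Why: Lindlar semihydrogenation adds hydrogen syn across the alkyne on the poisoned surface to give the (Z)-alkene, and the trisubstituted prenyl alkene and the ketone are not reduced on this catalyst.

Step 15
Reactants: 27 (S)-5-hydroxy-2-[3-((Z)-3-hydroxy-3-methylbut-1-en-1-yl)-4-methoxy-5-(3-methylbut-2-en-1-yl)phenyl]-7-(triisopropylsilyloxy)chroman-4-one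
Product: 28 (S)-5,7-dihydroxy-2-[3-((Z)-3-hydroxy-3-methylbut-1-en-1-yl)-4-methoxy-5-(3-methylbut-2-en-1-yl)phenyl]chroman-4-one
Conditions: Bu4NF, AcOH (1:1), THF, 0 °C
Reagents that add atoms: none
Why: Fluoride-mediated cleavage of the activated aryl silyl ether, buffered with acetic acid so that neither base-induced opening of ring C (loss of C2 configuration) nor acid-induced ionisation of the tertiary allylic alcohol can occur.

**Compound list**

1 | phloroglucinol | Oc1cc(O)cc(O)c1 | starting material
2 | 3,5-bis(methoxymethoxy)phenol | COCOc1cc(O)cc(OCOC)c1 | intermediate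
3 | 3,5-bis(methoxymethoxy)phenyl N-isopropylcarbamate | COCOc1cc(OCOC)cc(OC(=O)NC(C)C)c1 | intermediate
4 | 3,5-bis(methoxymethoxy)phenyl N-(tert-butyldimethylsilyl)-N-isopropylcarbamate | COCOc1cc(OCOC)cc(OC(=O)N(C(C)C)[Si](C)(C)C(C)(C)C)c1 | intermediate
5 | 2-lithio-3,5-bis(methoxymethoxy)phenyl N-(tert-butyldimethylsilyl)-N-isopropylcarbamate | COCOc1cc(OCOC)c([Li])c(OC(=O)N(C(C)C)[Si](C)(C)C(C)(C)C)c1 | intermediate
6 | 3,5-bis(methoxymethoxy)-2-(trimethylsilyl)phenyl N-(tert-butyldimethylsilyl)-N-isopropylcarbamate | COCOc1cc(OCOC)c([Si](C)(C)C)c(OC(=O)N(C(C)C)[Si](C)(C)C(C)(C)C)c1 | intermediate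
7 | 3,5-bis(methoxymethoxy)-2-(trimethylsilyl)phenyl N-isopropylcarbamate | COCOc1cc(OCOC)c([Si](C)(C)C)c(OC(=O)NC(C)C)c1 | intermediate
8 | 3,5-bis(methoxymethoxy)-2-(trimethylsilyl)phenol | COCOc1cc(OCOC)c([Si](C)(C)C)c(O)c1 | intermediate
9 | 3,5-bis(methoxymethoxy)-2-(trimethylsilyl)phenyl trifluoromethanesulfonate | COCOc1cc(OCOC)c([Si](C)(C)C)c(OS(=O)(=O)C(F)(F)F)c1 | intermediate
10 | methyl 3-bromo-4-hydroxybenzoate | COC(=O)c1ccc(O)c(Br)c1 | starting material
11 | methyl 3-bromo-4-hydroxy-5-iodobenzoate | COC(=O)c1cc(Br)c(O)c(I)c1 | intermediate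
12 | methyl 3-bromo-5-iodo-4-methoxybenzoate | COC(=O)c1cc(Br)c(OC)c(I)c1 | intermediate
13 | methyl acetate | CC(=O)OC | starting material
14 | lithium enolate of methyl acetate | C=C(OC)[O-].[Li+] | intermediate
15 | methyl 3-(3-bromo-5-iodo-4-methoxyphenyl)-3-oxopropanoate | COC(=O)CC(=O)c1cc(Br)c(OC)c(I)c1 | intermediate
16 | methyl (S)-3-(3-bromo-5-iodo-4-methoxyphenyl)-3-hydroxypropanoate | COc1c(I)cc([C@@H](O)CC(=O)OC)cc1Br | intermediate
17 | sodium alkoxide of 16 | COc1c(I)cc([C@@H]([O-])CC(=O)OC)cc1Br.[Na+] | intermediate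
18 | 3,5-bis(methoxymethoxy)benzyne | COCOC1=CC(OCOC)=CC#C1 | intermediate
19 | sodium 2-{[(S)-1-(3-bromo-5-iodo-4-methoxyphenyl)-3-methoxy-3-oxopropyl]oxy}-4,6-bis(methoxymethoxy)phenide | COc1c(I)cc([C@@H](Oc2cc(OCOC)cc(OCOC)[c-]2)CC(=O)OC)cc1Br.[Na+] | intermediate
20 | (S)-2-(3-bromo-5-iodo-4-methoxyphenyl)-5,7-bis(methoxymethoxy)chroman-4-one | COc1c(I)cc([C@@H]2CC(=O)c3c(OCOC)cc(OCOC)cc3O2)cc1Br | intermediate
21 | (S)-2-(3-bromo-5-iodo-4-methoxyphenyl)-5,7-dihydroxychroman-4-one | COc1c(I)cc([C@@H]2CC(=O)c3c(O)cc(O)cc3O2)cc1Br | intermediate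
22 | (S)-2-(3-bromo-5-iodo-4-methoxyphenyl)-5-hydroxy-7-(triisopropylsilyloxy)chroman-4-one | COc1c(I)cc([C@@H]2CC(=O)c3c(O)cc(O[Si](C(C)C)(C(C)C)C(C)C)cc3O2)cc1Br | intermediate
23 | 2-methyl-3-butyn-2-ol | CC(C)(O)C#C | starting material
24 | (S)-2-[3-bromo-5-(3-hydroxy-3-methylbut-1-yn-1-yl)-4-methoxyphenyl]-5-hydroxy-7-(triisopropylsilyloxy)chroman-4-one | COc1c(C#CC(C)(C)O)cc([C@@H]2CC(=O)c3c(O)cc(O[Si](C(C)C)(C(C)C)C(C)C)cc3O2)cc1Br | intermediate
25 | tributyl(3-methylbut-2-en-1-yl)stannane | CCCC[Sn](CCCC)(CCCC)CC=C(C)C | starting material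
26 | (S)-5-hydroxy-2-[3-(3-hydroxy-3-methylbut-1-yn-1-yl)-4-methoxy-5-(3-methylbut-2-en-1-yl)phenyl]-7-(triisopropylsilyloxy)chroman-4-one | COc1c(C#CC(C)(C)O)cc([C@@H]2CC(=O)c3c(O)cc(O[Si](C(C)C)(C(C)C)C(C)C)cc3O2)cc1CC=C(C)C | intermediate
27 | (S)-5-hydroxy-2-[3-((Z)-3-hydroxy-3-methylbut-1-en-1-yl)-4-methoxy-5-(3-methylbut-2-en-1-yl)phenyl]-7-(triisopropylsilyloxy)chroman-4-one | COc1c(/C=C\C(C)(C)O)cc([C@@H]2CC(=O)c3c(O)cc(O[Si](C(C)C)(C(C)C)C(C)C)cc3O2)cc1CC=C(C)C | intermediate
28 | (S)-5,7-dihydroxy-2-[3-((Z)-3-hydroxy-3-methylbut-1-en-1-yl)-4-methoxy-5-(3-methylbut-2-en-1-yl)phenyl]chroman-4-one | COc1c(/C=C\C(C)(C)O)cc([C@@H]2CC(=O)c3c(O)cc(O)cc3O2)cc1CC=C(C)C | target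

**Step count**

Total step count: 15. Longest linear sequence: 11 steps (steps 1–4, then 9–15; the branch through steps 5–8 is equally long).

**Steps most likely to fail**

1. Step 9 (proposed method). The aryl anion may capture a proton before it acylates. The alkoxide may fragment by retro-aldol cleavage or β-elimination. Released methoxide may open ring C and erode the configuration at C2.
Fallback by known chemistry, setting out from keto ester 15 and phenol 2 and returning at 20:
 - Transfer hydrogenation of 15 with the enantiomeric catalyst RuCl[(R,R)-TsDPEN](p-cymene) in HCO2H/Et3N would give methyl (R)-3-(3-bromo-5-iodo-4-methoxyphenyl)-3-hydroxypropanoate F1.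
 - Mitsunobu etherification of this alcohol with 2 (PPh3, DIAD, toluene, 0 °C) would invert the carbinol carbon and give methyl (S)-3-[3,5-bis(methoxymethoxy)phenoxy]-3-(3-bromo-5-iodo-4-methoxyphenyl)propanoate F2.
 - Saponification (LiOH, THF/H2O, 0 °C, then dilute HCl) would give (S)-3-[3,5-bis(methoxymethoxy)phenoxy]-3-(3-bromo-5-iodo-4-methoxyphenyl)propanoic acid F3.
 - Trifluoroacetic anhydride (CH2Cl2, 0 °C) would close ring C by intramolecular Friedel–Crafts acylation at the carbon ortho to the ether oxygen of the phloroglucinol ring, giving 20. Partial loss of a methoxymethyl group here is harmless, since step 10 removes both.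
 - The open ether left by proton quench in step 9 is the same ester as the Mitsunobu product, so it can be carried through the same saponification and acylation.

2. Step 13. Oxidative addition at the electron-rich, ortho-alkoxy bromide may be slow, and allyl transposition during transfer from tin may attach the tertiary terminus (reverse prenyl).
Fallback, setting out from 24 and returning at 27:
 - Lindlar semihydrogenation of 24 (conditions of step 14) would give (S)-2-[3-bromo-5-((Z)-3-hydroxy-3-methylbut-1-en-1-yl)-4-methoxyphenyl]-5-hydroxy-7-(triisopropylsilyloxy)chroman-4-one F4.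
 - Stille coupling with allyltributylstannane, whose symmetrical allyl group cannot transpose (Pd(PPh3)4, DMF, 90 °C), would give (S)-2-[3-allyl-5-((Z)-3-hydroxy-3-methylbut-1-en-1-yl)-4-methoxyphenyl]-5-hydroxy-7-(triisopropylsilyloxy)chroman-4-one F5.
 - Cross-metathesis with 2-methyl-2-butene (second-generation Grubbs catalyst, RuCl2(H2IMes)(PCy3)(=CHPh), CH2Cl2, 40 °C) would convert the allyl into the prenyl group and give 27. The hindered (Z)-alkene next to the tertiary carbinol should not take part.

3. Step 3. Lithiation may occur between the two acetal ethers instead of next to the carbamate, and the silyl triflate may cleave an acetal ether.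
Fallback, setting out from 2 and returning at 8:
 - Amine-directed ortho-bromination of 2 (NBS, iPr2NH cat., CH2Cl2, 0 °C) would give 2-bromo-3,5-bis(methoxymethoxy)phenol F6.
 - Hexamethyldisilazane (THF, 65 °C) would give [2-bromo-3,5-bis(methoxymethoxy)phenoxy]trimethylsilane F7.
 - n-BuLi (THF, −78 °C) would effect bromine–lithium exchange and 1,3 O-to-C silyl migration (retro-Brook rearrangement) to lithium 3,5-bis(methoxymethoxy)-2-(trimethylsilyl)phenoxide F8.
 - Aqueous NH4Cl quench of the phenoxide gives phenol 8, which is triflated with PhNTf2 and DBU as in the second half of step 4 to give 9.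

**Further compounds**

F1 | step 9 | methyl (R)-3-(3-bromo-5-iodo-4-methoxyphenyl)-3-hydroxypropanoate | COc1c(I)cc([C@H](O)CC(=O)OC)cc1Br
F2 | step 9 | methyl (S)-3-[3,5-bis(methoxymethoxy)phenoxy]-3-(3-bromo-5-iodo-4-methoxyphenyl)propanoate | COc1c(I)cc([C@@H](Oc2cc(OCOC)cc(OCOC)c2)CC(=O)OC)cc1Br
F3 | step 9 | (S)-3-[3,5-bis(methoxymethoxy)phenoxy]-3-(3-bromo-5-iodo-4-methoxyphenyl)propanoic acid | COc1c(I)cc([C@@H](Oc2cc(OCOC)cc(OCOC)c2)CC(=O)O)cc1Br
F4 | step 13 | (S)-2-[3-bromo-5-((Z)-3-hydroxy-3-methylbut-1-en-1-yl)-4-methoxyphenyl]-5-hydroxy-7-(triisopropylsilyloxy)chroman-4-one | COc1c(/C=C\C(C)(C)O)cc([C@@H]2CC(=O)c3c(O)cc(O[Si](C(C)C)(C(C)C)C(C)C)cc3O2)cc1Br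
F5 | step 13 | (S)-2-[3-allyl-5-((Z)-3-hydroxy-3-methylbut-1-en-1-yl)-4-methoxyphenyl]-5-hydroxy-7-(triisopropylsilyloxy)chroman-4-one | COc1c(/C=C\C(C)(C)O)cc([C@@H]2CC(=O)c3c(O)cc(O[Si](C(C)C)(C(C)C)C(C)C)cc3O2)cc1CC=C
F6 | step 3 | 2-bromo-3,5-bis(methoxymethoxy)phenol | COCOc1cc(O)c(Br)c(OCOC)c1
F7 | step 3 | [2-bromo-3,5-bis(methoxymethoxy)phenoxy]trimethylsilane | COCOc1cc(O[Si](C)(C)C)c(Br)c(OCOC)c1
F8 | step 3 | lithium 3,5-bis(methoxymethoxy)-2-(trimethylsilyl)phenoxide | COCOc1cc(OCOC)c([Si](C)(C)C)c([O-])c1.[Li+]
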